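Weigh the partner with care and leave the clock alone: the reckoning below, from the runs in hand, says why.

| flask | starting material | partner | protic impurity | remark | time |
|---|---|---|---|---|---|
| grey | 0.25 M | 0.25 M | 0.025 M | run made earlier |  |
| blue | 1 M | 0.25 M | 0.025 M | run made earlier |  |
| teal | 0.50 M | 0.38 M | 0.025 M | run made earlier |  |
| flask | 0.50 M | 0.250 M | 0.0250 M |  | 8.0 h |

| run | time / h | target / % | starting material / % |
|---|---|---|---|
| grey | 0.417 | 58.1 | 14.8 |
| grey | 0.667 | 53.2 | 13.9 |
| grey | 0.833 | 50.8 | 15.1 |
| grey | 1.33 | 48.6 | 14.4 |
| grey | 2.00 | 47.7 | 14.2 |
| grey | 3.00 | 46.6 | 13.8 |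
| grey | 5.00 | 46.6 | 12.8 |
| blue | 0.250 | 20.5 | 72.4 |
| blue | 0.667 | 17.0 | 72.6 |
| blue | 1.33 | 15.6 | 73.2 |
| blue | 2.00 | 14.5 | 72.9 |
| blue | 3.00 | 15.6 | 72.8 |
| blue | 4.00 | 15.0 | 73.0 |
| blue | 5.00 | 14.9 | 73.0 |
| teal | 0.417 | 52.5 | 25.5 |
| teal | 0.667 | 48.8 | 25.1 |
| teal | 1.33 | 45.1 | 24.9 |
| teal | 2.50 | 44.0 | 24.6 |
| teal | 5.00 | 43.7 | 25.1 |

(scatter of a reading: 0.5 percentage points)

- the numbers in the tables scatter by 0.5 percentage points (one standard deviation)
- on the list of suspects stand: starting material + partner <-> target; starting material + partner <-> isomer of the product; starting material + protic impurity -> quenched substrate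
- the reaction counts as stopped when no species that holds the starting material changes by six tenths of a point or more over the second half of the time

1. at 8.0 h, what has stopped the reaction, if anything has (forward and back rates have come level / the partner has run out first / all of the starting material has reacted / it is still moving)
2. target at 8.0 h, in percent of the starting material charged

We read the grey run at its last point, where the target stood at 46.6 % as it had at 3.00 h. We assume that the impurity has quenched its whole charge and that the isomer of the product holds the rest of the balance:

bound fraction (target plus isomer) = 0.772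

target share = 46.6 % / 0.772 = 0.604

This target share, the part of the bound material that stands as target once the early excess has drained, is a reading of the split under thermodynamic control. In the flask the partner is the limiting reagent of the addition, its 0.500 of the charge lying below the 0.950 of starting material that the impurity leaves, so we count it as wholly bound:

target = 0.604 × 0.500 = 30.2 %

The grey target read the same at 3.00 h and 5.00 h, both earlier than 8.0 h, so we expect this flask to have come level by then.

The forecast names forward and back rates have come level and 29.5 %, a little below our figure, with “the system is at equilibrium, with partner small but nonzero”; the flask gives forward and back rates have come level and 29.2 %.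

    starting material + partner ⇌ target (K = 58.0 M⁻¹, k = 0.290 M⁻¹ s⁻¹)
    starting material + partner ⇌ isomer of the product (K = 37.0 M⁻¹, k = 0.0130 M⁻¹ s⁻¹)
    starting material + protic impurity → quenched substrate (k = 0.0730 M⁻¹ s⁻¹)

By 0.800 h the flask held target 32.5 %, isomer 15.1 % and quenched substrate 5.00 %, with the impurity at 0 %. While the partner in the flask went from 4.69 % to 4.28 % of its charge, target fell and isomer of the product rose, to 29.2 % and 18.6 % by 4.00 h, and at 80.0 h the target stands at 29.2 %. We had counted the partner as wholly bound, but 4.3 % of it stayed free, and the target share on what was bound gives 28.9 %.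

In the neighbour with 0.15 M of partner, the target share times 0.300 gives 18.1 %; the computed target there is 17.7 %.

The runs stem from a simulated flask on assumed constants; scatter was added.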